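Remark on the chemistry: the two ring B hydroxyls are carried as isopropyl ethers, because benzyl aryl ethers are cleaved by BCl3 and by thiolates and could not wait for a closing hydrogenolysis; and since the formyl carbon of isovanillin is para to its methoxy group whereas C1' is meta to the 5'-methoxy group, that carbon is converted into the oxygen-bearing C2' by Dakin oxidation and the alkyne is attached at a new ring position (the skeletons of both key-step partners and of the key-step product are unchanged).

## Structural features

The target is a flavone: benzene ring A is fused through C4a–C8a to 4-pyranone ring C, which carries phenyl ring B on C2 through the C2–C1' bond. It contains no stereocentre, so no relative or absolute configuration has to be set. Ring A is hexasubstituted: besides the two fusion atoms it bears OH at C5, OMe at C6, OH at C7 and OMe at C8. C3 of ring C carries OMe, and ring B carries OH at C2' and C4' and OMe at C5' (a 1,2,4-trioxygenated ring). The fragile points are the electron-rich polyphenol (ring B is a para-methoxyphenol that oxidises readily in basic, aerated media), the pyranone, which opens when hard nucleophiles add to C2, and the methyl ethers on O3 and O6, which sit beside chelating sites and can be lost to strong Lewis acids. The real difficulty is ring A: with no C–H left, neither the acyl carbon C4 nor O1 can be introduced by electrophilic substitution, and the four oxygens must end up differentiated as 5,7-OH against 6,8-OMe. The key step exploits the fact that C8a (bearing O1) and C4a (bearing C4) are neighbours and that C5, C6, C7 and C8 all carry oxygen. As the tetramethyl ether this unit is mirror symmetric about the axis through the middle of the C4a–C8a bond, so ring A can come from 3,4,5,6-tetramethoxybenzyne, which accepts oxygen and acyl carbon on its two aryne carbons without any regiochemical question. Once the carbonyl is in place it differentiates the oxygens, because O5 and O7 are ortho and para to the acyl-bearing C4a while O6 and O8 are meta.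

## Logic of the disconnections

28 to 27: the O5–CH3, O2'–CH(CH3)2 and O4'–CH(CH3)2 bonds are cut. The methyl ether peri to the carbonyl is the one ether on ring A that a chelating boron trihalide removes selectively, and the same reagent strips secondary alkyl aryl ethers, so three groups can fall in one final operation. The gain is that the oxidation-prone tetraphenol exists only at the very end. The demand is that the methyl ethers on O3, O6, O8 and O5' survive, which calls for low temperature and tolerance of the free 7-hydroxyl.

27 to 26: the O7–CH3 bond is cut. O7 is para to the acyl-bearing C4a and gives the best phenoxide leaving group, so an SN2 demethylation by a thiolate can single it out. The gain is a ring A in which all four oxygens are methyl ethers, which is the symmetric form. The demand is discrimination against the O5 and O3 methyl ethers and complete inertness of the ring B ethers to SN2 attack, which is why they are secondary alkyl ethers.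

26 to 25 to 22: first the O3–CH3 bond, then the C3–O bond is cut. C3–H is the only acidic vinylic C–H of the pyranone, so the oxygen can be added after the ring system is complete, by deprotonation, borylation and oxidation, followed by O-methylation. The gain is a C3-unsubstituted flavone, which is exactly what an alkynoic acid delivers. The demand is that the amide base deprotonates C3 and does not add to C2 or metalate ring B.

22 to 11 and 19 (through 21 and 20): the O1–C8a, C4–C4a and O1–C2 bonds are cut, which opens ring C and separates ring A from the rest. The cut is made here because a persubstituted ring A cannot be acylated or oxygenated by substitution, whereas aryne 20 accepts both atoms at once. The gain is large: two fragments of similar size, one of them symmetric. The demand is that acyl transfer within the aryne adduct beats protonation and that 21 closes in the 6-endo sense.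

11 to 8 to 7: the C–Si and O–S bonds are cut (silyl migration from oxygen to carbon after halogen–lithium exchange, then triflation), followed by the C–Br bond. The ortho-silyl triflate is chosen because only a fluoride-triggered aryne source tolerates the carboxylic acid partner. The gain is a simple pentasubstituted phenol. The demand is trivial regiochemistry in the bromination, since 7 has a single C–H.

7 to 4 to 3 to 1: a ring C–O bond is cut (directed lithiation, borylation, oxidation), then an O–CH3 bond, then the C–O bond made by Dakin oxidation of the aldehyde. Each cut removes one oxygen or one methyl group and leads back to a cheap trioxygenated benzaldehyde. The demand is only that lithiation of 4 finds one of two equivalent positions.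

19 to 17 and 18: the C1'–C(sp) bond is cut. Coupling an aryl iodide directly with 18 installs the complete three-carbon acid in one step. The demand is that the electron-rich arylpropiolic acid does not decarboxylate under the coupling.

17 to 16 to 15 to 13 to 12: the C–I bond, an O–isopropyl bond, the C–O bond of a Dakin oxidation and a second O–isopropyl bond are cut in turn. The Dakin step turns the formyl carbon of 12 into the future C2' oxygen, which gives the 1,2,4-trioxygenation pattern with methoxy in the right place. Iodination of 16 is then directed to the one carbon that is ortho to one isopropoxy group and para to the other.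

## Other disconnections considered

Alternative 1: The cut is made at the three methoxy C–O bonds on C6, C8 and C5'. No skeletal bond and no ring is touched, and the whole C15 framework with five of its oxygens is bought as morin A3. In the forward direction A3 would be benzylated on O7, O2' and O4', methylated on O3 and brominated three times to give tribromide A2. Heating A2 with sodium methoxide and CuBr (Ullmann-type methoxylation) should then replace all three bromines in one operation and give A1, which needs only hydrogenolysis to reach 28.
- In its favour: it is the shortest route on paper (roughly seven steps against fifteen), uses one cheap starting material and makes no C–C bond. Its endgame needs no selective demethylation, because O5 stays free and O7, O2' and O4' carry benzyl groups. On step economy and on the endgame it is better than the chosen plan.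
- Against it: the five hydroxyls of A3 must be sorted, and O3 and O2' are close in reactivity, so clean 7,2',4'-tribenzylation followed by 3-methylation is uncertain. Bromination must hit C6, C8 and C5' and spare C3'. The triple copper-mediated exchange has to succeed at three different sites in hot methoxide, where hydrodebromination at each site, methoxide attack at C2 with pyranone opening, and copper binding by the chelated 5-hydroxyl all compete. Partly exchanged products would be very close in polarity.
- Comparison: structurally, the chosen plan fixes the position of every oxygen by construction, while this one depends on substitution selectivity at three sites. Mechanistically, three Ullmann exchanges on one substrate are no less demanding than one aryne cascade. The two plans are equal in keeping the ring B oxygens differentiated throughout.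

Alternative 2: The cut removes ring B by breaking C5'–C6', C1'–C2' and C2'–C3'. In the forward direction the terminal alkyne of 2-ethynylchromone A5, the zerovalent chromium carbene complex A6, (CO)5Cr=C(OMe)C(OtBu)=CH2, and one CO ligand would combine in a Dötz benzannulation to give A4.
- In its favour: the regiochemistry of ring B follows from the terminal alkyne, whose substituted carbon ends next to the new phenol. The three ring B oxygens arrive already differentiated (free 2'-OH, 4'-O-tert-butyl, 5'-OMe). Ring A of A4 carries benzyl groups on O5 and O7, so the endgame is acid plus hydrogenolysis with no selective demethylation, which is better than the chosen plan at that stage.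
- Against it: A5 already contains the complete hexasubstituted ring A with 5,7 and 6,8 differentiated, plus the 3-methoxy group. The hardest part of the target is therefore not solved but moved into a long linear synthesis of A5. The alkyne of A5 is conjugated to the pyranone and is electron-poor, a class that tends to divert to cyclobutenones, furans or indenes and is open to Michael addition. A6 is an uncommon alpha-alkoxyvinyl carbene, used stoichiometrically, with chromium waste.
- Comparison: it builds one ring and three skeletal bonds, as the chosen key step does, so the two are equal in bond count. It is less convergent and, counting the route to A5, longer.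

Alternative 3: The cut is at C8–C8a, with C4a–C5 made one step earlier by adding a metalated pyranone to the mixed squarate A9. In the forward direction, heating cyclobutenone A8 would open it to a dienylketene. The ketene carbon would bond to pyranone C6 in a 6π electrocyclisation, and tautomerisation would give the 5,8-hydroquinone A7 (Moore-type ring expansion).
- In its favour: ring A is built de novo with all four oxygens. In A7 the 8-hydroxyl can be methylated selectively because the 5-hydroxyl is chelated, and O7 is marked as an isopropyl ether. This differentiates ring A without any nucleophilic demethylation, which is better than the chosen plan in that respect.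
- Against it: A9 has two nearly equivalent carbonyls, so addition must distinguish methoxy from isopropoxy neighbours, and a mixture with the 6-isopropoxy-7-methoxy isomer is likely. A C5-metalated 3-methoxy-2-aryl-4-pyranone is a base-sensitive Michael acceptor of doubtful stability. The electrocyclisation has to engage a pyranone C=C and not an arene. A7 is easily oxidised to the 5,8-quinone.
- Comparison: it forms one ring, as the chosen step does, but only one skeletal bond in the key step against three. It needs a similar number of steps after the key step (methylation and two kinds of deprotection). Its regiochemical risk lies in the fragment union, exactly where the symmetric aryne of the chosen plan has none.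

Key step: step 11

## Route

Step 1
Reactants: 1 2,3,4-trimethoxybenzaldehyde
Product: 3 2,3,4-trimethoxyphenol, via 2,3,4-trimethoxyphenyl formate 2 (not isolated)
Conditions: mCPBA, CH2Cl2, 0 °C to rt; aq. NaHCO3 wash; K2CO3 (cat.), MeOH, rt
Reagents that add atoms: mCPBA (3-chloroperoxybenzoic acid), O=C(OO)c1cccc(Cl)c1
Why: Dakin-type Baeyer–Villiger oxidation; the aryl group, made electron rich by ortho and para methoxy groups, migrates in preference to hydride, and the formate is methanolysed to the phenol.

Step 2
Reactants: 3 2,3,4-trimethoxyphenol
Product: 4 1,2,3,4-tetramethoxybenzene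
Conditions: MeI, K2CO3, acetone, reflux
Reagents that add atoms: iodomethane, CI
Why: Williamson ether synthesis on an unhindered phenoxide.

Step 3
Reactants: 4 1,2,3,4-tetramethoxybenzene
Product: 7 2,3,4,5-tetramethoxyphenol, via (2,3,4,5-tetramethoxyphenyl)lithium 5 (not isolated), via dimethyl (2,3,4,5-tetramethoxyphenyl)boronate 6 (not isolated)
Conditions: n-BuLi, TMEDA, THF, 0 °C; B(OMe)3, −78 °C to rt; 30% H2O2, AcOH, 0 °C to rt
Reagents that add atoms: hydrogen peroxide, OO
Why: Directed ortho-lithiation (the two free positions are equivalent and each is ortho to a methoxy group), borylation and oxidative C–B to C–O migration give the phenol in one pot, replacing a formylation and a second Dakin oxidation.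

Step 4
Reactants: 7 2,3,4,5-tetramethoxyphenol
Product: 8 2-bromo-3,4,5,6-tetramethoxyphenol
Conditions: NBS, CH2Cl2, −20 °C, dark
Reagents that add atoms: N-bromosuccinimide, O=C1CCC(=O)N1Br
Why: Electrophilic aromatic bromination; the ring has a single C–H, ortho to the hydroxyl, and the low temperature and anhydrous medium should hold back oxidation to a quinone.

Step 5
Reactants: 8 2-bromo-3,4,5,6-tetramethoxyphenol
Product: 11 2,3,4,5-tetramethoxy-6-(trimethylsilyl)phenyl trifluoromethanesulfonate, via (2-bromo-3,4,5,6-tetramethoxyphenoxy)trimethylsilane 9 (not isolated), via lithium 2,3,4,5-tetramethoxy-6-(trimethylsilyl)phenoxide 10 (not isolated)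
Conditions: HMDS, THF, reflux; concentrate; n-BuLi, THF, −100 °C to −78 °C; Tf2O, −100 °C to rt
Reagents that add atoms: hexamethyldisilazane, C[Si](C)(C)N[Si](C)(C)C; trifluoromethanesulfonic anhydride, O=S(=O)(OS(=O)(=O)C(F)(F)F)C(F)(F)F
Why: O-Silylation, bromine–lithium exchange and 1,3 O-to-C silyl shift (retro-Brook rearrangement) give the ortho-silyl phenoxide, which is triflated in the same flask; this is the standard entry to ortho-silylaryl triflates.

Step 6
Reactants: 12 isovanillin (3-hydroxy-4-methoxybenzaldehyde)
Product: 13 3-isopropoxy-4-methoxybenzaldehyde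
Conditions: 2-bromopropane, K2CO3, DMF, 70 °C
Reagents that add atoms: 2-bromopropane, CC(C)Br
Why: Williamson ether synthesis; the isopropyl ether is chosen because it resists thiolate and is removed by BCl3.

Step 7
Reactants: 13 3-isopropoxy-4-methoxybenzaldehyde
Product: 15 3-isopropoxy-4-methoxyphenol, via 3-isopropoxy-4-methoxyphenyl formate 14 (not isolated)
Conditions: mCPBA, CH2Cl2, 0 °C to rt; aq. NaHCO3 wash; K2CO3 (cat.), MeOH, rt
Reagents that add atoms: mCPBA (3-chloroperoxybenzoic acid), O=C(OO)c1cccc(Cl)c1
Why: Dakin-type Baeyer–Villiger oxidation favoured by the para-methoxy group; it converts the formyl carbon into the future C2' oxygen, para to the methoxy group.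

Step 8
Reactants: 15 3-isopropoxy-4-methoxyphenol
Product: 16 2,4-diisopropoxy-1-methoxybenzene
Conditions: 2-bromopropane, K2CO3, DMF, 70 °C
Reagents that add atoms: 2-bromopropane, CC(C)Br
Why: Williamson ether synthesis.

Step 9
Reactants: 16 2,4-diisopropoxy-1-methoxybenzene
Product: 17 1-iodo-2,4-diisopropoxy-5-methoxybenzene
Conditions: NIS, TFA (cat.), MeCN, 0 °C to rt
Reagents that add atoms: N-iodosuccinimide, O=C1CCC(=O)N1I
Why: Electrophilic aromatic iodination; C5 of 16 is ortho to one isopropoxy group and para to the other, whereas C3 is shielded between two isopropoxy groups and C6 is activated only by one ortho methoxy group.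

Step 10
Reactants: 17 1-iodo-2,4-diisopropoxy-5-methoxybenzene; 18 propiolic acid
Product: 19 3-(2,4-diisopropoxy-5-methoxyphenyl)propiolic acid
Conditions: Pd(PPh3)4 (cat.), DBU, DMSO, 35 °C; aq. HCl
Reagents that add atoms: none
Why: Copper-free Sonogashira-type coupling of an aryl iodide with propiolic acid; near room temperature the carboxyl group is kept, and the absence of copper salts disfavours decarboxylation.

Step 11
Reactants: 11 2,3,4,5-tetramethoxy-6-(trimethylsilyl)phenyl trifluoromethanesulfonate; 19 3-(2,4-diisopropoxy-5-methoxyphenyl)propiolic acid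
Product: 22 2',4'-diisopropoxy-5,6,7,8,5'-pentamethoxyflavone, via 3,4,5,6-tetramethoxybenzyne 20 (not isolated), via ortho-hydroxyaryl ynone 21 (not isolated)
Conditions: CsF (excess), THF, sealed tube, 125 °C
Reagents that add atoms: none
Why: Fluoride removes the silyl group of 11 and triflate leaves, releasing aryne 20; the caesium carboxylate of 19 adds through oxygen to one aryne carbon, and the aryl anion on the neighbouring carbon attacks the ester carbonyl through a four-membered ring that opens to the ortho-acyl phenoxide of 21, a net insertion of the aryne into the C–O bond of the acid that forms O1–C8a and C4–C4a. The phenoxide then adds to the alkyne carbon bearing ring B in a 6-endo-dig oxa-Michael closure, which forms O1–C2 and ring C, and the acid proton ends on C3. The closest known reaction type is the fluoride-mediated C–O insertion of arynes into carboxylic acids to give ortho-hydroxyaryl ketones, which continues to flavones when the acid is an arylpropiolic acid. No stereocentre is formed. No regiocontrol of the aryne addition is needed, because 20 is mirror symmetric and both orientations give the same product. The step does need acyl transfer to outrun protonation of the aryl anion, which would stop at the aryl ester; the high temperature, the aprotic medium and the intramolecular four-centre transfer favour this, and the flanking methoxy group stabilises the anion inductively without blocking it. It also needs 6-endo closure and not 5-exo closure to an aurone, which the Michael polarity of the ynone secures in an aprotic medium free of carbophilic metals.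

Step 12
Reactants: 22 2',4'-diisopropoxy-5,6,7,8,5'-pentamethoxyflavone
Product: 25 3-hydroxy-2',4'-diisopropoxy-5,6,7,8,5'-pentamethoxyflavone, via 3-lithioflavone 23 (not isolated), via flavon-3-ylboronic acid dimethyl ester 24 (not isolated)
Conditions: LiN(iPr)2, THF, −78 °C; B(OMe)3, −78 °C to rt; 30% H2O2, AcOH, 0 °C to rt
Reagents that add atoms: hydrogen peroxide, OO
Why: Regioselective C3 lithiation of a flavone (C3–H is the most acidic C–H, next to the carbonyl), borylation and oxidation is an established way to flavonols; the isopropyl and methyl ethers are inert to the amide base at −78 °C.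

Step 13
Reactants: 25 3-hydroxy-2',4'-diisopropoxy-5,6,7,8,5'-pentamethoxyflavone
Product: 26 2',4'-diisopropoxy-3,5,6,7,8,5'-hexamethoxyflavone
Conditions: MeI, K2CO3, acetone, reflux
Reagents that add atoms: iodomethane, CI
Why: Williamson methylation of the only free hydroxyl, the acidic 3-OH of the flavonol.

Step 14
Reactants: 26 2',4'-diisopropoxy-3,5,6,7,8,5'-hexamethoxyflavone
Product: 27 7-hydroxy-2',4'-diisopropoxy-3,5,6,8,5'-pentamethoxyflavone
Conditions: NaSEt (slight excess), DMF, 90 °C; aq. HCl
Reagents that add atoms: none
Why: SN2 demethylation by thiolate at the ether whose phenoxide is the best leaving group: O7 is para to the acyl-bearing C4a and twisted out of plane by two ortho methoxy groups, like the central ether of a 3,4,5-trimethoxyaryl ketone. The secondary isopropyl ethers resist SN2 attack, and the phenoxide formed slows any second cleavage.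

Step 15
Reactants: 27 7-hydroxy-2',4'-diisopropoxy-3,5,6,8,5'-pentamethoxyflavone
Product: 28 5,7,2',4'-tetrahydroxy-3,6,8,5'-tetramethoxyflavone
Conditions: BCl3 (excess), CH2Cl2, −78 °C to 0 °C; MeOH, then aq. HCl, under argon
Reagents that add atoms: none
Why: BCl3 chelates between the C4 carbonyl and O5 and cleaves that peri-methyl ether, and it cleaves aryl isopropyl ethers through their secondary cation character. Non-chelated aryl methyl ethers (O6, O8, O5') and the 3-methyl ether should survive at or below 0 °C.

## Compound list

1 | 2,3,4-trimethoxybenzaldehyde | COc1ccc(C=O)c(OC)c1OC | starting material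
2 | 2,3,4-trimethoxyphenyl formate | COc1ccc(OC=O)c(OC)c1OC | intermediate
3 | 2,3,4-trimethoxyphenol | COc1ccc(O)c(OC)c1OC | intermediate
4 | 1,2,3,4-tetramethoxybenzene | COc1ccc(OC)c(OC)c1OC | intermediate
5 | (2,3,4,5-tetramethoxyphenyl)lithium | [Li]c1cc(OC)c(OC)c(OC)c1OC | intermediate
6 | dimethyl (2,3,4,5-tetramethoxyphenyl)boronate | COB(OC)c1cc(OC)c(OC)c(OC)c1OC | intermediate
7 | 2,3,4,5-tetramethoxyphenol | COc1cc(O)c(OC)c(OC)c1OC | intermediate
8 | 2-bromo-3,4,5,6-tetramethoxyphenol | COc1c(Br)c(O)c(OC)c(OC)c1OC | intermediate
9 | (2-bromo-3,4,5,6-tetramethoxyphenoxy)trimethylsilane | COc1c(Br)c(O[Si](C)(C)C)c(OC)c(OC)c1OC | intermediate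
10 | lithium 2,3,4,5-tetramethoxy-6-(trimethylsilyl)phenoxide | [Li+].COc1c([Si](C)(C)C)c([O-])c(OC)c(OC)c1OC | intermediate
11 | 2,3,4,5-tetramethoxy-6-(trimethylsilyl)phenyl trifluoromethanesulfonate | COc1c(OC)c(OC)c([Si](C)(C)C)c(OS(=O)(=O)C(F)(F)F)c1OC | intermediate
12 | isovanillin (3-hydroxy-4-methoxybenzaldehyde) | COc1ccc(C=O)cc1O | starting material
13 | 3-isopropoxy-4-methoxybenzaldehyde | COc1ccc(C=O)cc1OC(C)C | intermediate
14 | 3-isopropoxy-4-methoxyphenyl formate | COc1ccc(OC=O)cc1OC(C)C | intermediate
15 | 3-isopropoxy-4-methoxyphenol | COc1ccc(O)cc1OC(C)C | intermediate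
16 | 2,4-diisopropoxy-1-methoxybenzene | COc1ccc(OC(C)C)cc1OC(C)C | intermediate
17 | 1-iodo-2,4-diisopropoxy-5-methoxybenzene | COc1cc(I)c(OC(C)C)cc1OC(C)C | intermediate
18 | propiolic acid | C#CC(=O)O | starting material
19 | 3-(2,4-diisopropoxy-5-methoxyphenyl)propiolic acid | COc1cc(C#CC(=O)O)c(OC(C)C)cc1OC(C)C | intermediate
20 | 3,4,5,6-tetramethoxybenzyne | COC1=C(OC)C(OC)=C(OC)C#C1 | intermediate
21 | 3-(2,4-diisopropoxy-5-methoxyphenyl)-1-(2-hydroxy-3,4,5,6-tetramethoxyphenyl)prop-2-yn-1-one (present as its caesium phenoxide) | COc1cc(C#CC(=O)c2c(O)c(OC)c(OC)c(OC)c2OC)c(OC(C)C)cc1OC(C)C | intermediate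
22 | 2',4'-diisopropoxy-5,6,7,8,5'-pentamethoxyflavone | COc1cc(-c2cc(=O)c3c(OC)c(OC)c(OC)c(OC)c3o2)c(OC(C)C)cc1OC(C)C | intermediate
23 | 3-lithio-2',4'-diisopropoxy-5,6,7,8,5'-pentamethoxyflavone | COc1cc(-c2oc3c(OC)c(OC)c(OC)c(OC)c3c(=O)c2[Li])c(OC(C)C)cc1OC(C)C | intermediate
24 | dimethyl [2',4'-diisopropoxy-5,6,7,8,5'-pentamethoxyflavon-3-yl]boronate | COc1cc(-c2oc3c(OC)c(OC)c(OC)c(OC)c3c(=O)c2B(OC)OC)c(OC(C)C)cc1OC(C)C | intermediate
25 | 3-hydroxy-2',4'-diisopropoxy-5,6,7,8,5'-pentamethoxyflavone | COc1cc(-c2oc3c(OC)c(OC)c(OC)c(OC)c3c(=O)c2O)c(OC(C)C)cc1OC(C)C | intermediate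
26 | 2',4'-diisopropoxy-3,5,6,7,8,5'-hexamethoxyflavone | COc1cc(-c2oc3c(OC)c(OC)c(OC)c(OC)c3c(=O)c2OC)c(OC(C)C)cc1OC(C)C | intermediate
27 | 7-hydroxy-2',4'-diisopropoxy-3,5,6,8,5'-pentamethoxyflavone | COc1cc(-c2oc3c(OC)c(O)c(OC)c(OC)c3c(=O)c2OC)c(OC(C)C)cc1OC(C)C | intermediate
28 | 5,7,2',4'-tetrahydroxy-3,6,8,5'-tetramethoxyflavone | COc1cc(-c2oc3c(OC)c(O)c(OC)c(O)c3c(=O)c2OC)c(O)cc1O | target

## Step count and least certain steps

Total: 15 steps. Longest linear sequence: 10 steps (steps 1–5 or 6–10, then 11–15).

Step 11 (key step). The most likely failure is protonation of the aryl anion before acyl transfer, which would stop at the aryl ester; the acid itself supplies one proton per molecule. Thermal decarboxylation of the electron-rich caesium arylpropiolate and, less likely, 5-exo closure are further leaks. Fallback (sets out from 8 and 19, returns at 21 and then 22): the same three bonds are made stepwise by organolithium chemistry. 8 is protected with MOMCl/iPr2NEt as 1-bromo-2,3,4,5-tetramethoxy-6-(methoxymethoxy)benzene F1, and bromine–lithium exchange with n-BuLi at −78 °C gives [2,3,4,5-tetramethoxy-6-(methoxymethoxy)phenyl]lithium F2. 19 is converted with MeNHOMe·HCl and a carbodiimide into 3-(2,4-diisopropoxy-5-methoxyphenyl)-N-methoxy-N-methylpropiolamide F3. Addition of F2 to F3 gives 3-(2,4-diisopropoxy-5-methoxyphenyl)-1-[2,3,4,5-tetramethoxy-6-(methoxymethoxy)phenyl]prop-2-yn-1-one F4. HCl in MeOH frees the phenol 21, which K2CO3 in acetone closes to 22.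

Step 14. Regiocontrol of the SN2 demethylation may be lost, with the 3-methyl ether (whose oxygen is the next best leaving group) or the 5-methyl ether cleaved alongside or in place of the 7-methyl ether. Thiolate may also add to C2 and open the pyranone. Fallback (sets out from 22, returns at 28): the thiolate cleavage is moved ahead of the C3 oxygenation, where no 3-methyl ether exists.
- 22 with NaSEt in DMF should give 7-hydroxy-2',4'-diisopropoxy-5,6,8,5'-tetramethoxyflavone F5, which 2-bromopropane/K2CO3 caps as 2',4',7-triisopropoxy-5,6,8,5'-tetramethoxyflavone F6.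
- LiN(iPr)2 gives 3-lithio-2',4',7-triisopropoxy-5,6,8,5'-tetramethoxyflavone F7, B(OMe)3 gives dimethyl [2',4',7-triisopropoxy-5,6,8,5'-tetramethoxyflavon-3-yl]boronate F8, and H2O2/AcOH gives 3-hydroxy-2',4',7-triisopropoxy-5,6,8,5'-tetramethoxyflavone F9.
- MeI/K2CO3 gives 2',4',7-triisopropoxy-3,5,6,8,5'-pentamethoxyflavone F10, and BCl3 then removes the 5-methyl group and all three isopropyl groups to give 28.

Step 12. Deprotonation may be incomplete or misdirected (amide addition at C2, metalation of ring B), or the electron-rich flavonol may be over-oxidised during the peroxide treatment. Fallback (sets out from 22, returns at 25): electrophilic oxygen transfer replaces deprotonation. Dimethyldioxirane in acetone epoxidises the C2=C3 bond to racemic, cis-fused 2,3-epoxy-2',4'-diisopropoxy-5,6,7,8,5'-pentamethoxyflavanone F11, which a trace of TsOH isomerises to 25.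

Step 10. The electron-rich product may lose CO2 under the coupling and go on to the terminal alkyne or a diarylalkyne, or oxidative addition of the hindered, electron-rich iodide may be too slow at a temperature that preserves the acid. Fallback (sets out from 17, returns at 19): C–C coupling and carboxylation are separated. Sonogashira coupling of 17 with ethynyltrimethylsilane (Pd(PPh3)2Cl2, CuI, Et3N) gives [(2,4-diisopropoxy-5-methoxyphenyl)ethynyl]trimethylsilane F12. K2CO3 in MeOH gives 1-ethynyl-2,4-diisopropoxy-5-methoxybenzene F13, n-BuLi at −78 °C gives lithium (2,4-diisopropoxy-5-methoxyphenyl)acetylide F14, and CO2 followed by acid gives 19.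

Step 5. On this fully substituted ring the silyl shift may be slowed by crowding, so that the aryllithium is protonated or butylated before it rearranges, and triflation of the hindered phenoxide may be incomplete. Fallback (sets out from 7, returns at 11): the C–Si bond is made by directed metalation, with no bromination and no migration. 7 with ClCONEt2 and NaH gives 2,3,4,5-tetramethoxyphenyl N,N-diethylcarbamate F15. s-BuLi/TMEDA at −78 °C gives the ortho-lithiated carbamate, [2-(diethylcarbamoyloxy)-3,4,5,6-tetramethoxyphenyl]lithium F16, and TMSCl gives 2,3,4,5-tetramethoxy-6-(trimethylsilyl)phenyl N,N-diethylcarbamate F17. LiAlH4 in THF frees 2,3,4,5-tetramethoxy-6-(trimethylsilyl)phenol F18, and Tf2O/pyridine gives 11.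

## Further compounds

F1 | step 11 | 1-bromo-2,3,4,5-tetramethoxy-6-(methoxymethoxy)benzene | COCOc1c(Br)c(OC)c(OC)c(OC)c1OC
F2 | step 11 | [2,3,4,5-tetramethoxy-6-(methoxymethoxy)phenyl]lithium | [Li]c1c(OCOC)c(OC)c(OC)c(OC)c1OC
F3 | step 11 | 3-(2,4-diisopropoxy-5-methoxyphenyl)-N-methoxy-N-methylpropiolamide | CON(C)C(=O)C#Cc1cc(OC)c(OC(C)C)cc1OC(C)C
F4 | step 11 | 3-(2,4-diisopropoxy-5-methoxyphenyl)-1-[2,3,4,5-tetramethoxy-6-(methoxymethoxy)phenyl]prop-2-yn-1-one | COCOc1c(C(=O)C#Cc2cc(OC)c(OC(C)C)cc2OC(C)C)c(OC)c(OC)c(OC)c1OC
F5 | step 14 | 7-hydroxy-2',4'-diisopropoxy-5,6,8,5'-tetramethoxyflavone | COc1cc(-c2cc(=O)c3c(OC)c(OC)c(O)c(OC)c3o2)c(OC(C)C)cc1OC(C)C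
F6 | step 14 | 2',4',7-triisopropoxy-5,6,8,5'-tetramethoxyflavone | COc1cc(-c2cc(=O)c3c(OC)c(OC)c(OC(C)C)c(OC)c3o2)c(OC(C)C)cc1OC(C)C
F7 | step 14 | 3-lithio-2',4',7-triisopropoxy-5,6,8,5'-tetramethoxyflavone | COc1cc(-c2oc3c(OC)c(OC(C)C)c(OC)c(OC)c3c(=O)c2[Li])c(OC(C)C)cc1OC(C)C
F8 | step 14 | dimethyl [2',4',7-triisopropoxy-5,6,8,5'-tetramethoxyflavon-3-yl]boronate | COc1cc(-c2oc3c(OC)c(OC(C)C)c(OC)c(OC)c3c(=O)c2B(OC)OC)c(OC(C)C)cc1OC(C)C
F9 | step 14 | 3-hydroxy-2',4',7-triisopropoxy-5,6,8,5'-tetramethoxyflavone | COc1cc(-c2oc3c(OC)c(OC(C)C)c(OC)c(OC)c3c(=O)c2O)c(OC(C)C)cc1OC(C)C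
F10 | step 14 | 2',4',7-triisopropoxy-3,5,6,8,5'-pentamethoxyflavone | COc1cc(-c2oc3c(OC)c(OC(C)C)c(OC)c(OC)c3c(=O)c2OC)c(OC(C)C)cc1OC(C)C
F11 | step 12 | 2,3-epoxy-2',4'-diisopropoxy-5,6,7,8,5'-pentamethoxyflavanone (racemic, cis-fused; one enantiomer drawn) | O=C1c2c(OC)c(OC)c(OC)c(OC)c2O[C@]2(c3cc(OC)c(OC(C)C)cc3OC(C)C)O[C@H]12
F12 | step 10 | [(2,4-diisopropoxy-5-methoxyphenyl)ethynyl]trimethylsilane | COc1cc(C#C[Si](C)(C)C)c(OC(C)C)cc1OC(C)C
F13 | step 10 | 1-ethynyl-2,4-diisopropoxy-5-methoxybenzene | COc1cc(C#C)c(OC(C)C)cc1OC(C)C
F14 | step 10 | lithium (2,4-diisopropoxy-5-methoxyphenyl)acetylide | [Li]C#Cc1cc(OC)c(OC(C)C)cc1OC(C)C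
F15 | step 5 | 2,3,4,5-tetramethoxyphenyl N,N-diethylcarbamate | CCN(CC)C(=O)Oc1cc(OC)c(OC)c(OC)c1OC
F16 | step 5 | [2-(diethylcarbamoyloxy)-3,4,5,6-tetramethoxyphenyl]lithium | CCN(CC)C(=O)Oc1c([Li])c(OC)c(OC)c(OC)c1OC
F17 | step 5 | 2,3,4,5-tetramethoxy-6-(trimethylsilyl)phenyl N,N-diethylcarbamate | CCN(CC)C(=O)Oc1c([Si](C)(C)C)c(OC)c(OC)c(OC)c1OC
F18 | step 5 | 2,3,4,5-tetramethoxy-6-(trimethylsilyl)phenol | COc1c([Si](C)(C)C)c(O)c(OC)c(OC)c1OC
A1 | alternative 1 | 7,2',4'-tris(benzyloxy)-5-hydroxy-3,6,8,5'-tetramethoxyflavone | COc1cc(-c2oc3c(OC)c(OCc4ccccc4)c(OC)c(O)c3c(=O)c2OC)c(OCc2ccccc2)cc1OCc1ccccc1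
A2 | alternative 1 | 7,2',4'-tris(benzyloxy)-6,8,5'-tribromo-5-hydroxy-3-methoxyflavone | Brc1cc(-c2oc3c(Br)c(OCc4ccccc4)c(Br)c(O)c3c(=O)c2OC)c(OCc2ccccc2)cc1OCc1ccccc1
A3 | alternative 1 | morin (3,5,7,2',4'-pentahydroxyflavone) | O=c1c(O)c(-c2ccc(O)cc2O)oc2cc(O)cc(O)c12
A4 | alternative 2 | 5,7-bis(benzyloxy)-4'-tert-butoxy-2'-hydroxy-3,6,8,5'-tetramethoxyflavone | COc1cc(-c2oc3c(OC)c(OCc4ccccc4)c(OC)c(OCc4ccccc4)c3c(=O)c2OC)c(O)cc1OC(C)(C)C
A5 | alternative 2 | 5,7-bis(benzyloxy)-2-ethynyl-3,6,8-trimethoxy-4H-chromen-4-one | C#Cc1oc2c(OC)c(OCc3ccccc3)c(OC)c(OCc3ccccc3)c2c(=O)c1OC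
A6 | alternative 2 | pentacarbonyl[(1-tert-butoxyvinyl)(methoxy)carbene]chromium, (CO)5Cr=C(OMe)C(OtBu)=CH2 | COC(C(=C)OC(C)(C)C)=[Cr](=C=O)(=C=O)(=C=O)(=C=O)=C=O
A7 | alternative 3 | 2',4'-bis(benzyloxy)-5,8-dihydroxy-7-isopropoxy-3,6,5'-trimethoxyflavone | COc1cc(-c2oc3c(O)c(OC(C)C)c(OC)c(O)c3c(=O)c2OC)c(OCc2ccccc2)cc1OCc1ccccc1
A8 | alternative 3 | 4-{6-[2,4-bis(benzyloxy)-5-methoxyphenyl]-5-methoxy-4-oxo-4H-pyran-3-yl}-4-hydroxy-2-isopropoxy-3-methoxycyclobut-2-en-1-one (racemic; one enantiomer drawn) | COC1=C(OC(C)C)C(=O)[C@@]1(O)c1coc(-c2cc(OC)c(OCc3ccccc3)cc2OCc2ccccc2)c(OC)c1=O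
A9 | alternative 3 | 3-isopropoxy-4-methoxycyclobut-3-ene-1,2-dione | COC1=C(OC(C)C)C(=O)C1=O
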